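I take solid substrate as conserved and let each product take up one partner, so in each flask here:

target + isomer of the product + unreacted = whole charge
target + isomer of the product ≤ ceiling

The ceiling is the smaller of the whole charge and the partner's equivalents, both as fractions of the solid substrate charged. For the new flask it stands at 100 %, so partner should keep at least 23.1 % of its own charge.

| flask | solid substrate | partner | remark | time |
|---|---|---|---|---|
| autumn | 0.0034 M | 1.3 equiv | run made earlier |  |
| midnight | 0.0075 M | 1.3 equiv | run made earlier |  |
| flask | 0.0050 M | 1.30 equiv |  | 25 min |

| run | time / min | target / % | isomer of the product / % |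
|---|---|---|---|
| autumn | 5.00 | 74.5 | 21.4 |
| autumn | 10.0 | 79.7 | 23.4 |
| autumn | 15.0 | 78.0 | 22.9 |
| autumn | 20.0 | 78.0 | 22.8 |
| autumn | 25.0 | 77.0 | 20.3 |
| autumn | 30.0 | 77.1 | 22.4 |
| midnight | 2.00 | 81.3 | 11.5 |
| midnight | 6.00 | 84.0 | 14.9 |
| midnight | 10.0 | 84.5 | 15.0 |
| midnight | 15.0 | 86.1 | 14.1 |
| midnight | 25.0 | 87.2 | 18.8 |
| midnight | 30.0 | 84.9 | 15.7 |

(standard deviation of a reading: 1 percentage point)

- the analysis behind the earlier runs scatters by 1 percentage point, standard deviation
- at the start none of the solid substrate is in solution
- in a conversion other conformer counts as not yet reacted
- a reading or a percentage of target counts all its forms, free or not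
- what has only dissolved of solid substrate counts as not reacted
- the reaction counts as stopped when no species that holds the solid substrate changes by six tenths of a point or more over the second half of the time

1. the state of affairs at 25 min: stopped, and by what, or still going (for what has run out or reacted, a solid counts together with what of it has only dissolved; other conformer counts as not reacted) (it is still moving / the partner has run out first / all of the solid substrate has reacted / forward and back rates have come level)
2. the target standing at 25 min, as a percentage of the solid substrate charged
3. the isomer of the product standing at 25 min, as a percentage of the solid substrate charged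

My own bracket starts from the late readings, averaged. In the autumn run, from 10.0 min on, target reads 78.0 % and isomer 22.4 %. In the midnight run, from 6.00 min on, they read 85.3 % and 15.7 %. Their sums, 100 % and 101 %, sit at the ceiling within scatter, so I take target as the ceiling minus the isomer. I also assume the isomer falls steadily as concentration rises.

From above: target ≤ 84.3 %
From below: target ≥ 77.6 %

If that fall slows as it goes, the isomer lies under the straight line between the runs, at most 19.8 %. This tightens the lower bound:

target ≥ 80.2 %

The forecast says that all of the solid substrate has reacted, with target 81.5 % (79.8 % to 83.2 %) and isomer 18.6 % (16.9 % to 20.3 %), holding that “the reaction has stopped because the substrate is used up”. Its target lies inside my bracket.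

In the flask all of the solid substrate has reacted, with target 81.4 % and isomer 18.6 %, and that target is inside the bracket too.

    starting material ⇌ other conformer (K = 0.430, k = 0.00670 s⁻¹)
    starting material + partner → target (k = 5.20 M⁻¹ s⁻¹)
    partner + other conformer → isomer of the product (k = 10.0 M⁻¹ s⁻¹)
    solid substrate ⇌ starting material, rate k4*(cs4 - [starting material]) while solid is left; crystals form when [starting material] > cs4 (solubility = 4.80 mM, k = 0.220 s⁻¹)
    crystals ⇌ target, rate k5*(cs5 - [target]) while solid is left; crystals form when [target] > cs5 (solubility = 2.10 mM, k = 1.20 s⁻¹)

In this flask the two products add to >99.9 %, against the ceiling of 100 %, and partner keeps 23 % of its charge, as the reckoned 23.1 % said. Now take a neighbouring flask, like this one but charged with 0.780 equiv of partner. Its ceiling drops to 78.0 %, and partner becomes the limiting reagent. That neighbour gives target 60.0 % and isomer 18.0 %, together 78.0 %, with partner down to 0 %. Starting material stands there at 15.4 % and other conformer at 6.62 %.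

The data are calculated with made-up constants; scatter was added.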